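The numbers in the tables come from a simulation with made-up constants, and the scatter is random.

in all of them: left-handed substrate 0.20 M; right-handed substrate 0.20 M; gas 27 mM (held); catalyst 0.5 mol%
- red: added ligand 2.1 mM; run made earlier
- grey: added ligand 4.8 mM; run made earlier
- flask: added ligand 3.2 mM; time 30 h

- red (time / h: left-handed substrate / %, right-handed substrate / %): 4.00: 21.5, 50.6; 8.00: 2.7, 50.2; 12.0: 0.5, 48.6; 15.0: 0.6, 48.8; 20.0: 0, 48.9; 25.0: 0, 47.5
- grey (time / h: left-handed substrate / %, right-handed substrate / %): 4.00: 30.7, 49.6; 8.00: 18.2, 49.1; 12.0: 8.6, 49.9; 15.0: 5.0, 50.8; 20.0: 2.1, 50.0; 25.0: 0.5, 46.5

(readings scatter by 1 percentage point)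

- catalyst is single-handed; left-handed substrate and right-handed substrate are mirror images of each other, charged as a racemate, each of them at the stated concentration
- at the start none of partner is dissolved
- steps that have been proposed: catalyst + added ligand <-> idle complex; partner + catalyst + left-handed substrate -> catalyst + left-handed product; partner + catalyst + right-handed substrate -> catalyst + right-handed product; 2 partner -> self-condensation product; gas <-> partner
- an excess is the difference of the two amounts in percent of their sum
- an excess is below zero if the other one leads

* part of the left-handed substrate and right-handed substrate charged together that has reacted at 30 h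
* excess of left-handed product over right-handed product in the product at 30 h
* excess of right-handed substrate over left-handed substrate among what is left of the two at 30 h

Open the ledger with the catalyst: in the flask you charged 1.00 mM of it against 3.2 mM of added ligand, which makes it the limiting reagent of the binding. If you book every catalyst as idle complex, free ligand is the ligand charge minus the catalyst charge. Between readings the left-handed substrate falls in a pseudo-first-order way, and the red and grey runs give:

| run | free ligand | decay constant | product of the two |
|---|---|---|---|
| red | 1.10 mM | 0.519 h⁻¹ | 0.571 mM h⁻¹ |
| grey | 3.80 mM | 0.180 h⁻¹ | 0.684 mM h⁻¹ |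

Take the mean of these products as the clearing product, the late decay constant of the left-handed substrate times free ligand: 0.627 mM h⁻¹. The flask has 2.20 mM of free ligand, so its constant is 0.285 h⁻¹.

Book the left-handed half next. No partner is dissolved at the start, so give up the first 4.00 h, which leaves 0.0302 % of the total charge at 30 h; the rest is left-handed product. Then the right-handed half: the late means of red and grey, 48.2 % and 48.2 %, lie within the scatter of 1 percentage point, so these readings do not show how the drift goes with ligand, although the proposed step for the right-handed substrate runs through the same catalyst; as a rough entry, not a scaled one, I pool the two runs, and the drift comes to 2.4 points, booked as right-handed product. The books close at 52.3 % reacted, 91.0 % excess in the product and 99.9 % in the substrate.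

The forecast, holding that “the rate goes roughly as” inverse free ligand, gives 51.6 % (50.6 % to 53.5 %), 93.8 % (86.5 % to 97.5 %) and 99.8 % (99.2 % to 100 %).

    catalyst + added ligand ⇌ idle complex, settled at all times (K = 1500 L mol⁻¹)
    partner + catalyst + left-handed substrate → catalyst + left-handed product (k = 17.0 L² mol⁻² s⁻¹)
    partner + catalyst + right-handed substrate → catalyst + right-handed product (k = 0.120 L² mol⁻² s⁻¹)
    2 partner → self-condensation product (k = 0.00330 L mol⁻¹ s⁻¹)
    gas ⇌ partner, rate k5*(csat - [partner]) (kL = 5.90 × 10⁻⁴ s⁻¹)

The flask gives 52.6 % reacted, 90.1 % excess in the product and 99.9 % in the substrate. At 30.0 h it holds 21.6 % of its catalyst free and 78.4 % as idle complex, which leaves 2.42 mM of free ligand against my 2.20 mM. For the neighbour flask with 0.0080 M of added ligand, free ligand is 7.00 mM, so the clearing product gives a constant of 0.0896 h⁻¹ and, with the same lag, 9.73 % of its left-handed charge remaining; that neighbour flask holds 4.7 % at 30.0 h.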